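Ring A (the formyl arene) is grown on the diaryl ether oxygen O7 of ring B, so the C–O bond flanked by four ortho substituents never has to be made by coupling. The benzannulation of an ester-substituted vinylketene with a ring-B aryl ynol ether builds ring A in one operation and sets its contiguous C(OH), C(CHO, masked as acetal) and C(OAr) carbons, with the carboxyl carbon next to the methyl-bearing carbon. The precursor is the chromanone whose O7 carries a 3,3-dimethoxypropynyl group, O6 a MOM group and O8 a methyl group; its partner is a tert-butyl vinyl diazo ketoester. One acid treatment, lactonization and demethylation then give the depsidone.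

Key step: step 9

Remark: ring A is the formyl-bearing arene and ring B the benzo ring of the chromanone; chromanone locants are used for ring B, so in the target O6 is the lactone oxygen, O7 the ether oxygen and O8 the free hydroxyl. In names, Ar stands for the 8-methoxy-6-(methoxymethoxy)-2,2,5-trimethyl-4-oxochroman-7-yl group.
Remark: the ring-A carboxyl is carried as a tert-butyl ester, because a benzoate flanked by methyl and aryloxy groups resists saponification, whereas acid frees it together with the acetal and the MOM ether.
Remark: 2,2-dimethoxyacetaldehyde (7) is assumed to be used as the commercial aqueous solution, extracted into CH2Cl2 and dried before use.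

Step 1
Reactants: 1 2,3-dimethoxy-5-methyl-1,4-benzoquinone
Product: 2 2,3-dimethoxy-5-methylbenzene-1,4-diol
Conditions: Na2S2O4, EtOAc/H2O, rt
Reagents that add atoms: none
Why: Dithionite reduction of the quinone gives the hydroquinone, which is used at once because it re-oxidizes in air.

Step 2
Reactants: 2 2,3-dimethoxy-5-methylbenzene-1,4-diol; 3 3-methylbut-2-enoic acid
Product: 4 6-hydroxy-7,8-dimethoxy-2,2,5-trimethylchroman-4-one
Conditions: P2O5/MeSO3H, 70 °C
Reagents that add atoms: none
Why: Friedel–Crafts acylation at the only unsubstituted ring carbon followed by intramolecular oxa-Michael addition of the flanking phenol should close the 2,2-dimethylchromanone in one pot and leave the phenol next to the methyl group free.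

Step 3
Reactants: 4 6-hydroxy-7,8-dimethoxy-2,2,5-trimethylchroman-4-one
Product: 5 7,8-dimethoxy-6-(methoxymethoxy)-2,2,5-trimethylchroman-4-one
Conditions: MOMCl, iPr2NEt, CH2Cl2, 0 °C → rt
Reagents that add atoms: chloromethyl methyl ether (MOMCl), COCCl
Why: Williamson-type O-alkylation of the single phenol gives a MOM ether that tolerates thiolate, base and light and later falls in acid together with the acetal and the ester.

Step 4
Reactants: 5 7,8-dimethoxy-6-(methoxymethoxy)-2,2,5-trimethylchroman-4-one
Product: 6 7-hydroxy-8-methoxy-6-(methoxymethoxy)-2,2,5-trimethylchroman-4-one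
Conditions: NaSEt, DMF, 100 °C; then AcOH
Reagents that add atoms: none
Why: SN2 demethylation by thiolate should be selective for the C7 methoxy, which is para to the ketone (best phenoxide leaving group) and twisted by two ortho oxygens, whereas the C8 methoxy is meta to the carbonyl and the MOM acetal is inert to thiolate.

Step 5
Reactants: 7 2,2-dimethoxyacetaldehyde
Product: 8 1,1-dibromo-3,3-dimethoxyprop-1-ene
Conditions: CBr4, PPh3, Et3N, CH2Cl2, 0 °C
Reagents that add atoms: carbon tetrabromide, BrC(Br)(Br)Br
Why: Ramirez dibromo-olefination (first stage of the Corey–Fuchs sequence) of the aldehyde, buffered with Et3N so that the acetal stays intact.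

Step 6
Reactants: 6 7-hydroxy-8-methoxy-6-(methoxymethoxy)-2,2,5-trimethylchroman-4-one; 8 1,1-dibromo-3,3-dimethoxyprop-1-ene
Product: 9 (Z)-1-bromo-3,3-dimethoxyprop-1-enyl ether ArO–C(Br)=CH–CH(OMe)2
Conditions: CuI (10 mol%), 2,2'-bipyridine (20 mol%), K3PO4, toluene, 110 °C
Reagents that add atoms: none
Why: Copper-catalysed Ullmann-type C–O coupling of a phenol with a 1,1-dibromoalkene, in which the less hindered C–Br bond trans to the acetal carbon reacts, which fixes the Z geometry and leaves bromine anti to the vinyl hydrogen.

Step 7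
Reactants: 9 (Z)-1-bromo-3,3-dimethoxyprop-1-enyl ether ArO–C(Br)=CH–CH(OMe)2
Product: 10 7-[(3,3-dimethoxyprop-1-yn-1-yl)oxy]-8-methoxy-6-(methoxymethoxy)-2,2,5-trimethylchroman-4-one (ArO–C≡C–CH(OMe)2)
Conditions: KOtBu, THF, −40 → 0 °C
Reagents that add atoms: none
Why: Anti-periplanar E2 dehydrobromination of the 1-bromo enol ether should give the aryl ynol ether, which has no hydrogen on the carbon attached to oxygen and so cannot fragment to a ketene by a retro-ene path.

Step 8
Reactants: 11 tert-butyl diazoacetate; 12 2-methylprop-2-enal (methacrolein)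
Product: 14 tert-butyl 2-diazo-4-methyl-3-oxopent-4-enoate, via hydroxy diazo ester 13 (not isolated)
Conditions: DBU (cat.), DMSO, rt; then IBX, rt
Reagents that add atoms: none
Why: DBU-catalysed aldol-type 1,2-addition of the diazoacetate to the enal gives the racemic allylic carbinol, whose stereocenter is removed at once by IBX oxidation in the same pot, so the diazo group never meets an acid chloride or HCl.

Step 9
Reactants: 10 7-[(3,3-dimethoxyprop-1-yn-1-yl)oxy]-8-methoxy-6-(methoxymethoxy)-2,2,5-trimethylchroman-4-one; 14 tert-butyl 2-diazo-4-methyl-3-oxopent-4-enoate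
Product: 19 tert-butyl 2-(aryloxy)-3-(dimethoxymethyl)-4-hydroxy-6-methylbenzoate (aryl = Ar), via vinylketene 15 (not isolated), via vinylcyclobutenone 16 (not isolated), via dienylketene 17 (not isolated), via cyclohexadienone 18 (not isolated)
Conditions: hν (violet LED, ca. 400 nm), 14 (1.5 equiv, slow addition), degassed ClCH2CH2Cl, rt; then 80 °C
Reagents that add atoms: none
Why: Proposed new method: light near 400 nm, absorbed by the diazo ketoester but not by the chromanone of 10, should trigger a Wolff rearrangement in which the isopropenyl group shifts to the carbene carbon to give vinylketene 15; the acetal-bearing alkyne carbon of 10 then bonds to the ketene carbonyl carbon in a [2+2] cycloaddition across the ketene C=C bond to give vinylcyclobutenone 16, which opens on warming (four-electron electrocyclic, reversible) to dienylketene 17, closes to cyclohexadienone 18 and enolizes to phenol 19. Counting the 1,2-shift, four C–C bonds are made in the flask, three of them in the annulation proper, and the ketene carbonyl ends as the ring-A hydroxyl with the acetal carbon between it and the aryloxy carbon and the ester beside the methyl group. The closest known reaction type is the Danheiser benzannulation of vinylketenes (from unsaturated α-diazo ketones or cyclobutenones) with alkoxy- or siloxyalkynes; a ketene that also bears an ester on its α-carbon has not been paired in it with an acetal-substituted aryl ynol ether. Ring A closes by thermal disrotatory six-electron electrocyclization of the (Z)-dienylketene, and no stereocenter remains, since the racemic quaternary carbon of 16 becomes aromatic. The step needs [2+2] addition at the ketene C=C bond in preference to oxa-[4+2] capture through the ester carbonyl, and a single alkyne orientation; the first is expected because an ester C=O is a weak heterodiene terminus, the second is fixed by the ynol ether oxygen, which makes the remote carbon the nucleophilic one. Reversible opening of 16 should funnel both olefin geometries into the dienylketene that can cyclize, and slow addition of 14 keeps the ketene from acylating the product phenol.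

Step 10
Reactants: 19 tert-butyl 2-(aryloxy)-3-(dimethoxymethyl)-4-hydroxy-6-methylbenzoate (aryl = Ar)
Product: 20 3-formyl-4-hydroxy-2-[(6-hydroxy-8-methoxy-2,2,5-trimethyl-4-oxochroman-7-yl)oxy]-6-methylbenzoic acid
Conditions: TFA/CH2Cl2/H2O, 0 °C → rt
Reagents that add atoms: water, O
Why: Acid-mediated acetal hydrolysis, MOM ether hydrolysis and tert-butyl ester acidolysis (loss of isobutene) should occur in one operation, while the C8 methyl ether, the ketone and the diaryl ether are inert to cold aqueous TFA.

Step 11
Reactants: 20 3-formyl-4-hydroxy-2-[(6-hydroxy-8-methoxy-2,2,5-trimethyl-4-oxochroman-7-yl)oxy]-6-methylbenzoic acid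
Product: 21 O8-methyl ether of the target (depsidone with the seven-membered lactone from the ring-A carboxyl to O6 and OMe at C8)
Conditions: DCC, CH2Cl2 (high dilution), rt
Reagents that add atoms: none
Why: Carbodiimide-mediated lactonization (Steglich-type activation) should be regioselective, because only the C6 hydroxyl of ring B can reach the O-acylisourea intramolecularly: O8 is methylated and the ring-A hydroxyl is para to the carboxyl and hydrogen-bonded to the aldehyde.

Step 12
Reactants: 21 O8-methyl ether of the target
Product: 22 CNP0271978.0 (target depsidone with free C8 hydroxyl on ring B)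
Conditions: BCl3, CH2Cl2, −78 → 0 °C; then H2O
Reagents that add atoms: none
Why: Lewis-acid ether cleavage, in which BCl3 binds the methoxy oxygen that is flanked by two ortho oxygens and twisted out of the ring plane (the most basic ether oxygen) and chloride removes the methyl group by SN2; the aryl ester lactone, the chelated hydroxy aldehyde and the chromanone should survive at low temperature.

Compound list
1 | 2,3-dimethoxy-5-methyl-1,4-benzoquinone | COC1=C(OC)C(=O)C(C)=CC1=O | starting material
2 | 2,3-dimethoxy-5-methylbenzene-1,4-diol | COc1c(OC)c(O)c(C)cc1O | intermediate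
3 | 3-methylbut-2-enoic acid | CC(C)=CC(O)=O | starting material
4 | 6-hydroxy-7,8-dimethoxy-2,2,5-trimethylchroman-4-one | COc1c(OC)c2OC(C)(C)CC(=O)c2c(C)c1O | intermediate
5 | 7,8-dimethoxy-6-(methoxymethoxy)-2,2,5-trimethylchroman-4-one | COCOc1c(C)c2C(=O)CC(C)(C)Oc2c(OC)c1OC | intermediate
6 | 7-hydroxy-8-methoxy-6-(methoxymethoxy)-2,2,5-trimethylchroman-4-one | COCOc1c(C)c2C(=O)CC(C)(C)Oc2c(OC)c1O | intermediate
7 | 2,2-dimethoxyacetaldehyde | COC(OC)C=O | starting material
8 | 1,1-dibromo-3,3-dimethoxyprop-1-ene | COC(OC)C=C(Br)Br | intermediate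
9 | 7-{[(1Z)-1-bromo-3,3-dimethoxyprop-1-en-1-yl]oxy}-8-methoxy-6-(methoxymethoxy)-2,2,5-trimethylchroman-4-one | COC(OC)/C=C(\Br)Oc1c(OCOC)c(C)c2C(=O)CC(C)(C)Oc2c1OC | intermediate
10 | 7-[(3,3-dimethoxyprop-1-yn-1-yl)oxy]-8-methoxy-6-(methoxymethoxy)-2,2,5-trimethylchroman-4-one | COC(OC)C#COc1c(OCOC)c(C)c2C(=O)CC(C)(C)Oc2c1OC | intermediate
11 | tert-butyl diazoacetate | CC(C)(C)OC(=O)C=[N+]=[N-] | starting material
12 | 2-methylprop-2-enal (methacrolein) | CC(=C)C=O | starting material
13 | tert-butyl 2-diazo-3-hydroxy-4-methylpent-4-enoate (racemic) | CC(=C)C(O)C(=[N+]=[N-])C(=O)OC(C)(C)C | intermediate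
14 | tert-butyl 2-diazo-4-methyl-3-oxopent-4-enoate | CC(=C)C(=O)C(=[N+]=[N-])C(=O)OC(C)(C)C | intermediate
15 | tert-butyl 3-methyl-2-(oxomethylidene)but-3-enoate (vinylketene) | CC(=C)C(=C=O)C(=O)OC(C)(C)C | intermediate
16 | tert-butyl 2-(ArO)-3-(dimethoxymethyl)-4-oxo-1-(prop-1-en-2-yl)cyclobut-2-ene-1-carboxylate (racemic) | COC(OC)C1=C(Oc2c(OCOC)c(C)c3C(=O)CC(C)(C)Oc3c2OC)C(C(C)=C)(C(=O)OC(C)(C)C)C1=O | intermediate
17 | tert-butyl (2Z)-2-[1-(ArO)-2-(dimethoxymethyl)-3-oxoprop-2-en-1-ylidene]-3-methylbut-3-enoate (dienylketene) | O=C=C(C(OC)OC)/C(Oc1c(OCOC)c(C)c2C(=O)CC(C)(C)Oc2c1OC)=C(\C(C)=C)C(=O)OC(C)(C)C | intermediate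
18 | tert-butyl 6-(ArO)-5-(dimethoxymethyl)-2-methyl-4-oxocyclohexa-1,5-diene-1-carboxylate | O=C1CC(C)=C(C(=O)OC(C)(C)C)C(Oc2c(OCOC)c(C)c3C(=O)CC(C)(C)Oc3c2OC)=C1C(OC)OC | intermediate
19 | tert-butyl 2-(ArO)-3-(dimethoxymethyl)-4-hydroxy-6-methylbenzoate | CC(C)(C)OC(=O)c1c(C)cc(O)c(C(OC)OC)c1Oc1c(OCOC)c(C)c2C(=O)CC(C)(C)Oc2c1OC | intermediate
20 | 3-formyl-4-hydroxy-2-[(6-hydroxy-8-methoxy-2,2,5-trimethyl-4-oxochroman-7-yl)oxy]-6-methylbenzoic acid | Cc1cc(O)c(C=O)c(Oc2c(O)c(C)c3C(=O)CC(C)(C)Oc3c2OC)c1C(O)=O | intermediate
21 | O8-methyl ether of the target: depsidone with the lactone from the ring-A carboxyl to O6, the ether at O7 and OMe at C8 of the chromanone | Cc1cc(O)c(C=O)c2c1C(=O)Oc1c(C)c3c(c(OC)c1O2)OC(C)(C)CC3=O | intermediate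
22 | CNP0271978.0: depsidone in which ring A (carboxyl, aryloxy, formyl, hydroxyl, H, methyl in sequence) is joined to the 2,2,5-trimethylchroman-4-one through the lactone at O6 and the ether at O7, with free OH at C8 | Cc1cc(O)c(C=O)c2c1C(=O)Oc1c(C)c3c(c(O)c1O2)OC(C)(C)CC3=O | target

Total step count: 12.
Longest linear sequence: 10 steps (steps 1, 2, 3, 4, 6, 7, 9, 10, 11 and 12, from quinone 1).

Steps most likely to fail

Step 9. The ketene may be captured through its ester carbonyl (oxa-[4+2]) or by the product phenol (O-acylation), the carbene may react without rearranging, or the [2+2] addition to the acetal-deactivated alkyne may be too slow. The fallback uses known chemistry (SNAr ether formation and palladium carbonylation), sets out from phenol 6 and comes back at acid 20. Commercial 3-fluoro-5-methylphenol is brominated para to the hydroxyl (NBS, MeCN, 0 °C) to give 4-bromo-3-fluoro-5-methylphenol F1, which is protected (MOMCl, iPr2NEt) as 2-bromo-1-fluoro-5-(methoxymethoxy)-3-methylbenzene F2. Lithiation between fluorine and the MOM ether (LiN(iPr)2, THF, −78 °C) and a DMF quench should give 3-bromo-2-fluoro-6-(methoxymethoxy)-4-methylbenzaldehyde F3. The potassium phenoxide of 6 then displaces the fluoride, which is activated by the ortho formyl group (K2CO3, DMF, 80 °C), to give 2-(ArO)-3-bromo-6-(methoxymethoxy)-4-methylbenzaldehyde F4. Hydroxycarbonylation of the aryl bromide (Pd(OAc)2, Xantphos, CO, K2CO3, dioxane/H2O, 90 °C) should give 2-(ArO)-3-formyl-4-(methoxymethoxy)-6-methylbenzoic acid F5, and the acid treatment of step 10 removes both MOM groups to give 20.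

Step 6. The hindered, electron-poor phenoxide may couple too slowly, so that base-induced loss of HBr from 8 and over-substitution take over. The fallback sets out from 6 and comes back at 10 without passing through 9. O-Alkylation of 6 with commercial 3-bromo-1,1-dimethoxypropan-2-one (K2CO3, acetone) gives 7-(3,3-dimethoxy-2-oxopropoxy)-8-methoxy-6-(methoxymethoxy)-2,2,5-trimethylchroman-4-one F6. Selective enolization of the more acidic aryloxymethyl ketone (LiN(SiMe3)2, 1 equiv, THF, −78 °C) and trapping with PhNTf2 should give (Z)-1-(ArO)-3,3-dimethoxyprop-1-en-2-yl trifluoromethanesulfonate F7. Elimination of triflate with KOtBu (THF, −78 °C) then gives ynol ether 10.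

Step 2. Conjugate C-alkylation of the arene by the protonated acid (leading towards a 4,4-dimethyl dihydrocoumarin), air oxidation of the hydroquinone or ether cleavage in the hot acid may compete with acylation. The fallback sets out from 2 and comes back at 4. Friedel–Crafts/Fries acetylation (AcOH, BF3·OEt2, 90 °C) gives 1-(2,5-dihydroxy-3,4-dimethoxy-6-methylphenyl)ethan-1-one F8. Kabbe condensation with acetone and pyrrolidine (MeOH, 60 °C) then closes the 2,2-dimethylchromanone 4.

Further compounds
F1 | step 9 | 4-bromo-3-fluoro-5-methylphenol | Cc1cc(O)cc(F)c1Br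
F2 | step 9 | 2-bromo-1-fluoro-5-(methoxymethoxy)-3-methylbenzene | Cc1cc(OCOC)cc(F)c1Br
F3 | step 9 | 3-bromo-2-fluoro-6-(methoxymethoxy)-4-methylbenzaldehyde | Cc1cc(OCOC)c(C=O)c(F)c1Br
F4 | step 9 | 2-(ArO)-3-bromo-6-(methoxymethoxy)-4-methylbenzaldehyde | Cc1cc(OCOC)c(C=O)c(Oc2c(OCOC)c(C)c3C(=O)CC(C)(C)Oc3c2OC)c1Br
F5 | step 9 | 2-(ArO)-3-formyl-4-(methoxymethoxy)-6-methylbenzoic acid | Cc1cc(OCOC)c(C=O)c(Oc2c(OCOC)c(C)c3C(=O)CC(C)(C)Oc3c2OC)c1C(O)=O
F6 | step 6 | 7-(3,3-dimethoxy-2-oxopropoxy)-8-methoxy-6-(methoxymethoxy)-2,2,5-trimethylchroman-4-one | COC(OC)C(=O)COc1c(OCOC)c(C)c2C(=O)CC(C)(C)Oc2c1OC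
F7 | step 6 | (Z)-1-(ArO)-3,3-dimethoxyprop-1-en-2-yl trifluoromethanesulfonate | COC(OC)/C(OS(=O)(=O)C(F)(F)F)=C/Oc1c(OCOC)c(C)c2C(=O)CC(C)(C)Oc2c1OC
F8 | step 2 | 1-(2,5-dihydroxy-3,4-dimethoxy-6-methylphenyl)ethan-1-one | CC(=O)c1c(C)c(O)c(OC)c(OC)c1O
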